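Start from a small charge. In the green run c(reagent) = 0.29 M stood above the 0.280 M of both substrates together, and left-handed product read 50.1% of those two substrates charged at 4.00 d.

| flask | left-handed substrate | right-handed substrate | reagent | free catalyst | remark |
|---|---|---|---|---|---|
| green | 0.14 M | 0.14 M | 0.29 M | 0.23 mM | run made earlier |
| blue | 0.22 M | 0.22 M | 0.29 M | 0.23 mM | run made earlier |
| red | 0.29 M | 0.29 M | 0.29 M | 0.35 mM | run made earlier |
| flask | 0.29 M | 0.29 M | 0.290 M | 0.23 mM |  |

- green (time / d: left-handed product / %): 0.500: 48.5; 1.25: 50.3; 2.50: 49.9; 4.00: 50.1
- blue (time / d: left-handed product / %): 0.333: 40.4; 0.833: 40.5; 1.67: 40.8; 4.00: 41.3
- red (time / d: left-handed product / %): 0.500: 32.6; 1.25: 32.6; 2.50: 32.5; 4.00: 32.4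

(standard deviation of a reading: 0.5 percentage points)

- free catalyst is single-handed; left-handed substrate and right-handed substrate are mirror images of each other, charged as a racemate, each of them at the stated concentration

- apparent order in free catalyst when 30% of the left-handed substrate and right-handed substrate together are converted (percent change of the rate of making left-handed product for one percent more free catalyst charged)
- factor on the rate of making left-handed product when 30% of the left-handed substrate and right-handed substrate together are converted if free catalyst is charged twice over

Now open a ledger on the red run, which has the flask's charges of substrate and reagent. There reagent is the limiting reagent. Average the four readings: 32.5%. Enter 0.189 M of reagent against left-handed product. Enter the remaining 0.101 M against right-handed product, an inference, since that product was not read. Close the books there.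

Work with fractions left, not fractions made: 34.9% of the left-handed substrate and 65.1% of the right-handed. Both substrates meet the same reagent and catalyst, so if each reacts in proportion to its own concentration, the logarithms of the two fractions keep a fixed ratio at any speed. Divide them. This gives the selectivity factor, read as 2.44.

It carries no rate, and the red readings move just 0.2 percentage points, less than their scatter. My own figure for the order is therefore an expectation, not a measurement: one, and a doubling gives two. The forecast gives the same, 1 and 2: “I therefore expect ordinary first-order behaviour”.

The flask gives an order of 1.0 and a factor of 2.00.

    reagent + free catalyst + left-handed substrate → free catalyst + left-handed product (k = 3.70 /M²/s)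
    reagent + free catalyst + right-handed substrate → free catalyst + right-handed product (k = 1.50 /M²/s)
    free catalyst → spent catalyst (k = 1.60 × 10⁻⁸ /s)

Twice the free catalyst multiplies the 0.932 h needed to reach 30% conversion by 0.500. Now raise the flask's right-handed fraction left after 4.00 d, 65%, to the power 2.44: this gives 35.0%, and the left-handed fraction left stands at 35%. Repeat on the blue run. Its readings average 40.8%, so the ledger leaves 49.7% of the right-handed substrate. The power gives 18.2%, against 18.4% of the left-handed substrate read.

The earlier runs and the new flask stem from a simulated flask on assumed constants, noise included.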